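**Retrosynthetic overview**

1. Numbering used below (not IUPAC): C1 bears N, C2 is the CH2, C3 the hydroxylated bridgehead, C4 the ketone, C5 the CH bridgehead, C6 the ring B carbinol, C7–C8 the epoxide (C8 on C3), C9 the carbinol next to C1; ring A = C1–C2–C3–C4–C5–C9, ring B = C3–C4–C5–C6–C7–C8.
2. Feature: the bridge C2–C1(N)–C9 of ring A is an L-serine unit (C9 from the carboxyl carbon, C2 from the CH2OH) and C3 is the α-carbon of a 2-alkoxycyclohexenone (C4=O, C3=C8) in ring B; C2–C3 is therefore cut into a dienolate (C3) and a serine cyclic sulfamidate (C2), and α-alkylation moves the alkene to C7=C8, where the epoxide is needed.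
3. Target ⇒ (PMB removal, C6–OH-directed epoxidation, desilylation, N-acylation with (E)-7-oxododec-2-enoic acid made by cross-metathesis) bicyclic carbamate ⇒ (key C2–C3 alkylation closing ring A) ring B enone carrying the N-Boc sulfamidate on the C9 chain.
4. Sulfamidate precursor ⇒ (C5–C9 syn-aldol) 2-(PMB-oxy)-5-silyloxycyclohexenone + N-Boc serinal acetonide; the enone ⇒ 4-silyloxycyclohexanone by proline α-aminoxylation (desymmetrisation) and a ketal → enol ether → enone sequence that fixes which carbon carries the ether oxygen.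
5. Ring order: ring B comes from the starting cyclohexanone, ring A is closed in the key step, the oxirane is made in the penultimate step.

Key step: step 11

Remark: step 1 is assumed to favour the 2,4-trans isomer (axial attack on the enamine); this isomer is carried on after chromatography, because the cis isomer would lead into the enantiomeric series.
Abbreviations: TBS = tert-butyldimethylsilyl, TMS = trimethylsilyl, PMB = 4-methoxybenzyl, Boc = tert-butoxycarbonyl.

**Route**

Step 1
Reactants: 1 4-(TBS-oxy)cyclohexan-1-one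
Product: 2 (2S,4R)-4-(TBS-oxy)-2-[(phenylamino)oxy]cyclohexan-1-one (2,4-trans)
Conditions: D-proline (20 mol%), PhNO (slow addition), DMF, 0 °C
Reagents that add atoms: nitrosobenzene, O=Nc1ccccc1
Why: Proline-catalysed α-aminoxylation (O-selective nitroso aldol) through the enamine; D-proline should set 2S, and axial attack on the half-chair enamine with the silyloxy group equatorial should select the enantiotopic α-carbon that gives the trans (2S,4R) isomer, which is separated from the minor cis isomer.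

Step 2
Reactants: 2 (2S,4R)-4-(TBS-oxy)-2-[(phenylamino)oxy]cyclohexan-1-one
Product: 3 (2S,4R)-4-(TBS-oxy)-2-hydroxycyclohexan-1-one
Conditions: H2 (1 atm), Pd/C, EtOAc, rt
Reagents that add atoms: none
Why: Hydrogenolysis of the weak N–O bond over palladium should leave the ketone, the silyl ether and both stereocentres untouched.

Step 3
Reactants: 4 4-methoxybenzyl alcohol
Product: 5 (4-methoxybenzyloxy)trimethylsilane
Conditions: Me3SiCl, Et3N, CH2Cl2, 0 °C → rt
Reagents that add atoms: chlorotrimethylsilane, C[Si](C)(C)Cl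
Why: Routine O-silylation of a primary alcohol with a chlorosilane and an amine base provides the alkoxysilane needed for the ketalisation.

Step 4
Reactants: 3 (2S,4R)-4-(TBS-oxy)-2-hydroxycyclohexan-1-one; 5 (4-methoxybenzyloxy)trimethylsilane
Product: 6 {[(1S,5R)-5-(TBS-oxy)-2,2-bis(4-methoxybenzyloxy)cyclohexyl]oxy}trimethylsilane
Conditions: 5 (3.3 equiv), Me3SiOTf (5 mol%), CH2Cl2, −78 → −30 °C; pyridine quench
Reagents that add atoms: none
Why: Silyl triflate-catalysed ketalisation of a ketone with an alkoxysilane (driven by formation of hexamethyldisiloxane, the α-hydroxyl being silylated in the same pot) places the PMB oxygen on C3, the former carbonyl carbon, without regiochemical ambiguity and without touching the two stereocentres.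

Step 5
Reactants: 6 {[(1S,5R)-5-(TBS-oxy)-2,2-bis(4-methoxybenzyloxy)cyclohexyl]oxy}trimethylsilane
Product: 8 (1S,5R)-5-(TBS-oxy)-2-(4-methoxybenzyloxy)cyclohex-2-en-1-ol, via trimethylsilyl ether 7 (not isolated)
Conditions: Me3SiOTf (1.2 equiv), i-Pr2NEt (1.5 equiv), CH2Cl2, −20 → 0 °C; then K2CO3, MeOH, 0 °C
Reagents that add atoms: none
Why: Silyl triflate/amine-promoted elimination of a ketal to an enol ether via the oxocarbenium ion, in which the hindered amine should remove a proton from the C8 methylene and not from the silyloxy-bearing C4, gives the C3=C8 enol ether, and basic methanolysis then frees the allylic C4 hydroxyl.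

Step 6
Reactants: 8 (1S,5R)-5-(TBS-oxy)-2-(4-methoxybenzyloxy)cyclohex-2-en-1-ol
Product: 9 (5R)-5-(TBS-oxy)-2-(4-methoxybenzyloxy)cyclohex-2-en-1-one
Conditions: Dess–Martin periodinane, pyridine, CH2Cl2, 0 °C → rt
Reagents that add atoms: none
Why: Dess–Martin oxidation of a secondary allylic alcohol gives the 2-alkoxy enone with the carbonyl at C4, a regiochemistry that O-alkylation of the unsymmetrical 1,2-dione would not guarantee; the C4 stereocentre is removed on purpose.

Step 7
Reactants: 9 (5R)-5-(TBS-oxy)-2-(4-methoxybenzyloxy)cyclohex-2-en-1-one; 10 tert-butyl (4S)-4-formyl-2,2-dimethyl-1,3-oxazolidine-3-carboxylate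
Product: 13 tert-butyl (4S)-4-[(R)-hydroxy{(1S,6R)-6-(TBS-oxy)-3-(4-methoxybenzyloxy)-2-oxocyclohex-3-en-1-yl}methyl]-2,2-dimethyl-1,3-oxazolidine-3-carboxylate, via lithium dienolate 11 (not isolated), via titanium dienolate 12 (not isolated)
Conditions: LiN(i-Pr)2 (1.05 equiv), THF, −78 °C; ClTi(Oi-Pr)3 (1.2 equiv), −78 → −40 °C; 10, −78 °C; aq. NH4Cl
Reagents that add atoms: none
Why: Aldol addition of a triisopropoxytitanium enolate (kinetic α′-deprotonation at C5, then Li-to-Ti exchange), a type of enolate that is syn-selective for cyclic ketones through a boat-like closed transition state; the aldehyde should approach C5 anti to the C6 silyloxy group and be attacked on its Felkin–Anh face (non-chelating titanium), so 5,9-syn, 5,6-trans and 9,1-anti are matched, whereas a boron enolate (chair transition state) would give the 5,9-anti epimer.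

Step 8
Reactants: 13 aldol adduct (free C9 hydroxyl)
Product: 14 tert-butyl (4S)-4-[(R)-(TBS-oxy){(1R,6R)-6-(TBS-oxy)-3-(4-methoxybenzyloxy)-2-oxocyclohex-3-en-1-yl}methyl]-2,2-dimethyl-1,3-oxazolidine-3-carboxylate
Conditions: TBSOTf, 2,6-lutidine, CH2Cl2, −78 → −40 °C
Reagents that add atoms: tert-butyldimethylsilyl triflate, CC(C)(C)[Si](C)(C)OS(=O)(=O)C(F)(F)F
Why: Silylation of a hindered secondary alcohol with a silyl triflate and 2,6-lutidine blocks C9–OH against deprotonation and retro-aldol cleavage in the key step; the change of the ring C-1 descriptor from S to R is a priority effect only.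

Step 9
Reactants: 14 bis-silyl ether with N,O-acetonide
Product: 15 tert-butyl N-[(1R,2S)-1-(TBS-oxy)-3-hydroxy-1-{(1R,6R)-6-(TBS-oxy)-3-(4-methoxybenzyloxy)-2-oxocyclohex-3-en-1-yl}propan-2-yl]carbamate
Conditions: BiBr3 (20 mol%), MeCN/H2O, rt
Reagents that add atoms: none
Why: Lewis acid-catalysed hydrolysis of the N,O-isopropylidene aminal, for which BiBr3 in wet MeCN is selective over Boc, secondary silyl ethers and the conjugated enol ether, frees the NH carbamate and the primary C2 hydroxyl.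

Step 10
Reactants: 15 N-Boc amino alcohol
Product: 17 tert-butyl (4S)-4-[(R)-(TBS-oxy){(1R,6R)-6-(TBS-oxy)-3-(4-methoxybenzyloxy)-2-oxocyclohex-3-en-1-yl}methyl]-1,2,3-oxathiazolidine-3-carboxylate 2,2-dioxide, via cyclic sulfamidite 16 (not isolated)
Conditions: SOCl2, pyridine, MeCN, −40 → 0 °C; then RuCl3·xH2O (0.5 mol%), NaIO4, MeCN/H2O, 0 °C, 15 min
Reagents that add atoms: thionyl chloride, O=S(Cl)Cl; sodium periodate, [Na+].[O-]I(=O)(=O)=O
Why: Standard two-stage cyclic sulfamidate synthesis, in which SOCl2 closes the sulfamidite on N and the C2 oxygen and the Ru-catalysed periodate oxidation at sulfur should outrun oxidation of the conjugated trisubstituted alkene at low catalyst loading and 0 °C; no stereocentre is touched.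

Step 11
Reactants: 17 ring B enone carrying the N-Boc cyclic sulfamidate
Product: 20 tert-butyl N-[(1S,4R,5R,6R,7S)-4,6-bis(TBS-oxy)-1-(4-methoxybenzyloxy)-9-oxobicyclo[3.3.1]non-2-en-7-yl]carbamate, via potassium dienolate 18 (not isolated), via potassium N-sulfamate 19 (not isolated)
Conditions: KN(SiMe3)2 (1.1 equiv), THF (0.01 M), −78 → 0 °C; then 10% aq. citric acid, rt
Reagents that add atoms: none
Why: KN(SiMe3)2 should remove a C7 hydrogen (the only α′ hydrogen, on C5, is tertiary, flanked by two silyloxy-bearing carbons and close to the carbonyl plane when the C5 chain is axial, and the linear dienolate is also the more stable one), and the α-carbon C3 of dienolate 18 then displaces the sulfamidate oxygen from C2 in an SN2 reaction, which forms C2–C3, ring A and the oxygenated quaternary centre and leaves the alkene at C7=C8. The closest known reactions are the C-alkylation of ketone and ester enolates by N-acyl 1,2-cyclic sulfamidates at the CH2–O carbon, the deconjugative α-alkylation of enone dienolates and the enolate-alkylation route to bicyclo[3.3.1]nonan-9-ones. Ring A closes in a 6-(enolendo)-exo-tet mode through a chair with the nitrogen on C1 equatorial and the C9 silyloxy group axial; with the leaving oxygen anti to C3, only this arrangement keeps N and O close enough to be bridged by sulfur. The new C3 centre is set by the tether, because the chain on C5 (trans to the C6 silyloxy group) can reach C3 only on its own face, and C1, C5, C6 and C9 are not touched. The step needs α- and not γ-alkylation (C7 is out of reach of the three-atom tether), C- and not O-alkylation (A(1,2) strain with the enolate oxygen holds the C5 chain axial, under the π face of C3 and away from the in-plane oxygen) and substitution at carbon rather than attack at sulfur or the Boc group (the CH2–O carbon is the normal site of attack on N-Boc sulfamidates); high dilution and low temperature hold back intermolecular alkylation and loss of a β-silyloxy group from any C5 enolate. Aqueous acid then hydrolyses N-sulfamate 19 to 20, whose bridgehead C5–H can no longer enolise.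

Step 12
Reactants: 20 bicyclic N-Boc carbamate
Product: 22 (1S,4R,5R,6R,7S)-7-amino-4,6-bis(TBS-oxy)-1-(4-methoxybenzyloxy)bicyclo[3.3.1]non-2-en-9-one, via trimethylsilyl carbamate 21 (not isolated)
Conditions: Me3SiOTf, 2,6-lutidine, CH2Cl2, 0 °C; then MeOH
Reagents that add atoms: none
Why: Boc cleavage by the silyl triflate/2,6-lutidine method (loss of the tert-butyl cation to a silyl carbamate, then methanolysis and decarboxylation) should spare the PMB ether, both silyl ethers and the β,γ-unsaturated ketone, which protic acid would not.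

Step 13
Reactants: 23 hex-5-enenitrile; 24 pentylmagnesium bromide
Product: 26 undec-1-en-6-one, via magnesium ketimide 25 (not isolated)
Conditions: Et2O, 0 °C → reflux; then 1 M HCl
Reagents that add atoms: water, O
Why: Grignard addition to a nitrile stops at the magnesium ketimide, which is hydrolysed to the ketone on acidic work-up; the terminal alkene is inert.

Step 14
Reactants: 26 undec-1-en-6-one; 27 acrylic acid
Product: 28 (2E)-7-oxododec-2-enoic acid
Conditions: second-generation Grubbs catalyst (3 mol%), CH2Cl2, 40 °C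
Reagents that add atoms: none
Why: Olefin cross-metathesis of a terminal alkene with acrylic acid is selective for the cross product and for the (E)-enoic acid, with loss of ethene.

Step 15
Reactants: 22 bicyclic amine; 28 (2E)-7-oxododec-2-enoic acid
Product: 29 (2E)-N-[(1S,4R,5R,6R,7S)-4,6-bis(TBS-oxy)-1-(4-methoxybenzyloxy)-9-oxobicyclo[3.3.1]non-2-en-7-yl]-7-oxododec-2-enamide
Conditions: N,N′-diisopropylcarbodiimide, HOBt, CH2Cl2, 0 °C → rt
Reagents that add atoms: none
Why: Carbodiimide/HOBt amide coupling, in which the primary amine is the only free nucleophile (all three oxygens are protected) and the (E)-alkene should not isomerise under neutral conditions.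

Step 16
Reactants: 29 bis-silyl amide
Product: 30 (2E)-N-[(1S,4R,5R,6R,7S)-4,6-dihydroxy-1-(4-methoxybenzyloxy)-9-oxobicyclo[3.3.1]non-2-en-7-yl]-7-oxododec-2-enamide
Conditions: HF·pyridine, THF/pyridine, 0 °C → rt
Reagents that add atoms: none
Why: Fluoride-mediated cleavage of both silyl ethers under buffered acidic conditions avoids the retro-aldol cleavage that a basic fluoride source could cause in these β-hydroxy ketones.

Step 17
Reactants: 30 allylic diol
Product: 31 (2E)-N-[(1S,2S,4S,5S,6S,7R,8S)-5,7-dihydroxy-1-(4-methoxybenzyloxy)-10-oxo-3-oxatricyclo[4.3.1.0(2,4)]decan-8-yl]-7-oxododec-2-enamide (epoxide syn to C6–OH)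
Conditions: VO(acac)2 (5 mol%), t-BuOOH, CH2Cl2, 0 °C → rt
Reagents that add atoms: tert-butyl hydroperoxide, CC(C)(C)OO
Why: Hydroxyl-directed epoxidation, in which the pseudo-axial allylic C6 hydroxyl delivers oxygen to its own face of C7=C8 (also the convex face away from ring A) and so sets C7 and C8 syn to C6–OH; the electron-poor alkene of the unsaturated amide should not react and the PMB ether keeps the tertiary α-ketol masked.

Step 18
Reactants: 31 O-PMB derivative of the target
Product: 32 (2E)-N-[(1S,2S,4S,5S,6S,7R,8S)-1,5,7-trihydroxy-10-oxo-3-oxatricyclo[4.3.1.0(2,4)]decan-8-yl]-7-oxododec-2-enamide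
Conditions: DDQ, CH2Cl2/pH 7 buffer, 0 °C → rt
Reagents that add atoms: none
Why: Oxidative PMB ether cleavage with DDQ (hydride abstraction, then hydrolysis of the oxocarbenium ion) under buffered neutral conditions should spare the epoxide, the β-hydroxy ketones and the unsaturated amide and frees the C3 tertiary alcohol.

**Compound list**

1 | 4-(TBS-oxy)cyclohexan-1-one | CC(C)(C)[Si](C)(C)OC1CCC(=O)CC1 | starting material
2 | (2S,4R)-4-(TBS-oxy)-2-[(phenylamino)oxy]cyclohexan-1-one | O=C1CC[C@@H](O[Si](C)(C)C(C)(C)C)C[C@@H]1ONc1ccccc1 | intermediate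
3 | (2S,4R)-4-(TBS-oxy)-2-hydroxycyclohexan-1-one | O=C1CC[C@@H](O[Si](C)(C)C(C)(C)C)C[C@@H]1O | intermediate
4 | 4-methoxybenzyl alcohol | COc1ccc(CO)cc1 | starting material
5 | (4-methoxybenzyloxy)trimethylsilane | COc1ccc(CO[Si](C)(C)C)cc1 | intermediate
6 | {[(1S,5R)-5-(TBS-oxy)-2,2-bis(4-methoxybenzyloxy)cyclohexyl]oxy}trimethylsilane | COc1ccc(COC2(OCc3ccc(OC)cc3)CC[C@@H](O[Si](C)(C)C(C)(C)C)C[C@@H]2O[Si](C)(C)C)cc1 | intermediate
7 | {[(1S,5R)-5-(TBS-oxy)-2-(4-methoxybenzyloxy)cyclohex-2-en-1-yl]oxy}trimethylsilane | COc1ccc(COC2=CC[C@@H](O[Si](C)(C)C(C)(C)C)C[C@@H]2O[Si](C)(C)C)cc1 | intermediate (not isolated)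
8 | (1S,5R)-5-(TBS-oxy)-2-(4-methoxybenzyloxy)cyclohex-2-en-1-ol | COc1ccc(COC2=CC[C@@H](O[Si](C)(C)C(C)(C)C)C[C@@H]2O)cc1 | intermediate
9 | (5R)-5-(TBS-oxy)-2-(4-methoxybenzyloxy)cyclohex-2-en-1-one | O=C1C(OCc2ccc(OC)cc2)=CC[C@@H](O[Si](C)(C)C(C)(C)C)C1 | intermediate
10 | tert-butyl (4S)-4-formyl-2,2-dimethyl-1,3-oxazolidine-3-carboxylate | O=C[C@@H]1COC(C)(C)N1C(=O)OC(C)(C)C | starting material
11 | lithium (3R)-3-(TBS-oxy)-6-(4-methoxybenzyloxy)cyclohexa-1,5-dien-1-olate | [Li+].[O-]C1=C[C@H](O[Si](C)(C)C(C)(C)C)CC=C1OCc1ccc(OC)cc1 | intermediate (not isolated)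
12 | triisopropoxytitanium (3R)-3-(TBS-oxy)-6-(4-methoxybenzyloxy)cyclohexa-1,5-dien-1-olate | CC(C)O[Ti](OC(C)C)(OC(C)C)OC1=C[C@H](O[Si](C)(C)C(C)(C)C)CC=C1OCc1ccc(OC)cc1 | intermediate (not isolated)
13 | tert-butyl (4S)-4-[(R)-hydroxy{(1S,6R)-6-(TBS-oxy)-3-(4-methoxybenzyloxy)-2-oxocyclohex-3-en-1-yl}methyl]-2,2-dimethyl-1,3-oxazolidine-3-carboxylate | CC(C)(C)OC(=O)N1[C@@H](COC1(C)C)[C@H](O)[C@@H]2C(=O)C(OCc3ccc(OC)cc3)=CC[C@H]2O[Si](C)(C)C(C)(C)C | intermediate
14 | tert-butyl (4S)-4-[(R)-(TBS-oxy){(1R,6R)-6-(TBS-oxy)-3-(4-methoxybenzyloxy)-2-oxocyclohex-3-en-1-yl}methyl]-2,2-dimethyl-1,3-oxazolidine-3-carboxylate | CC(C)(C)OC(=O)N1[C@@H](COC1(C)C)[C@H](O[Si](C)(C)C(C)(C)C)[C@@H]2C(=O)C(OCc3ccc(OC)cc3)=CC[C@H]2O[Si](C)(C)C(C)(C)C | intermediate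
15 | tert-butyl N-[(1R,2S)-1-(TBS-oxy)-3-hydroxy-1-{(1R,6R)-6-(TBS-oxy)-3-(4-methoxybenzyloxy)-2-oxocyclohex-3-en-1-yl}propan-2-yl]carbamate | CC(C)(C)OC(=O)N[C@@H](CO)[C@H](O[Si](C)(C)C(C)(C)C)[C@@H]1C(=O)C(OCc2ccc(OC)cc2)=CC[C@H]1O[Si](C)(C)C(C)(C)C | intermediate
16 | tert-butyl (4S)-4-[(R)-(TBS-oxy){(1R,6R)-6-(TBS-oxy)-3-(4-methoxybenzyloxy)-2-oxocyclohex-3-en-1-yl}methyl]-1,2,3-oxathiazolidine-3-carboxylate 2-oxide (both S-epimers) | CC(C)(C)OC(=O)N1[C@@H](COS1=O)[C@H](O[Si](C)(C)C(C)(C)C)[C@@H]2C(=O)C(OCc3ccc(OC)cc3)=CC[C@H]2O[Si](C)(C)C(C)(C)C | intermediate (not isolated)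
17 | tert-butyl (4S)-4-[(R)-(TBS-oxy){(1R,6R)-6-(TBS-oxy)-3-(4-methoxybenzyloxy)-2-oxocyclohex-3-en-1-yl}methyl]-1,2,3-oxathiazolidine-3-carboxylate 2,2-dioxide | CC(C)(C)OC(=O)N1[C@@H](COS1(=O)=O)[C@H](O[Si](C)(C)C(C)(C)C)[C@@H]2C(=O)C(OCc3ccc(OC)cc3)=CC[C@H]2O[Si](C)(C)C(C)(C)C | intermediate
18 | potassium linear dienolate of 17 (C4–O−, C4=C3, C8=C7) | [K+].CC(C)(C)OC(=O)N1[C@@H](COS1(=O)=O)[C@H](O[Si](C)(C)C(C)(C)C)[C@@H]2C([O-])=C(OCc3ccc(OC)cc3)C=C[C@H]2O[Si](C)(C)C(C)(C)C | intermediate (not isolated)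
19 | potassium N-Boc-N-sulfamate of the bicyclic amine (N–SO3K form of 20) | [K+].CC(C)(C)OC(=O)N([C@H]1C[C@@]2(OCc3ccc(OC)cc3)C(=O)[C@H]([C@H](O[Si](C)(C)C(C)(C)C)C=C2)[C@H]1O[Si](C)(C)C(C)(C)C)S(=O)(=O)[O-] | intermediate (not isolated)
20 | tert-butyl N-[(1S,4R,5R,6R,7S)-4,6-bis(TBS-oxy)-1-(4-methoxybenzyloxy)-9-oxobicyclo[3.3.1]non-2-en-7-yl]carbamate | CC(C)(C)OC(=O)N[C@H]1C[C@@]2(OCc3ccc(OC)cc3)C(=O)[C@H]([C@H](O[Si](C)(C)C(C)(C)C)C=C2)[C@H]1O[Si](C)(C)C(C)(C)C | intermediate
21 | trimethylsilyl N-[(1S,4R,5R,6R,7S)-4,6-bis(TBS-oxy)-1-(4-methoxybenzyloxy)-9-oxobicyclo[3.3.1]non-2-en-7-yl]carbamate | C[Si](C)(C)OC(=O)N[C@H]1C[C@@]2(OCc3ccc(OC)cc3)C(=O)[C@H]([C@H](O[Si](C)(C)C(C)(C)C)C=C2)[C@H]1O[Si](C)(C)C(C)(C)C | intermediate (not isolated)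
22 | (1S,4R,5R,6R,7S)-7-amino-4,6-bis(TBS-oxy)-1-(4-methoxybenzyloxy)bicyclo[3.3.1]non-2-en-9-one | N[C@H]1C[C@@]2(OCc3ccc(OC)cc3)C(=O)[C@H]([C@H](O[Si](C)(C)C(C)(C)C)C=C2)[C@H]1O[Si](C)(C)C(C)(C)C | intermediate
23 | hex-5-enenitrile | C=CCCCC#N | starting material
24 | pentylmagnesium bromide | CCCCC[Mg]Br | starting material
25 | N-(bromomagnesio) ketimine of undec-1-en-6-one | C=CCCCC(=N[Mg]Br)CCCCC | intermediate (not isolated)
26 | undec-1-en-6-one | C=CCCCC(=O)CCCCC | intermediate
27 | acrylic acid | C=CC(=O)O | starting material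
28 | (2E)-7-oxododec-2-enoic acid | CCCCCC(=O)CCC/C=C/C(=O)O | intermediate
29 | (2E)-N-[(1S,4R,5R,6R,7S)-4,6-bis(TBS-oxy)-1-(4-methoxybenzyloxy)-9-oxobicyclo[3.3.1]non-2-en-7-yl]-7-oxododec-2-enamide | CCCCCC(=O)CCC/C=C/C(=O)N[C@H]1C[C@@]2(OCc3ccc(OC)cc3)C(=O)[C@H]([C@H](O[Si](C)(C)C(C)(C)C)C=C2)[C@H]1O[Si](C)(C)C(C)(C)C | intermediate
30 | (2E)-N-[(1S,4R,5R,6R,7S)-4,6-dihydroxy-1-(4-methoxybenzyloxy)-9-oxobicyclo[3.3.1]non-2-en-7-yl]-7-oxododec-2-enamide | CCCCCC(=O)CCC/C=C/C(=O)N[C@H]1C[C@@]2(OCc3ccc(OC)cc3)C(=O)[C@H]([C@H](O)C=C2)[C@H]1O | intermediate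
31 | (2E)-N-[(1S,2S,4S,5S,6S,7R,8S)-5,7-dihydroxy-1-(4-methoxybenzyloxy)-10-oxo-3-oxatricyclo[4.3.1.0(2,4)]decan-8-yl]-7-oxododec-2-enamide | CCCCCC(=O)CCC/C=C/C(=O)N[C@H]1C[C@@]2(OCc3ccc(OC)cc3)C(=O)[C@H]([C@H](O)[C@@H]3O[C@@H]32)[C@H]1O | intermediate
32 | (2E)-N-[(1S,2S,4S,5S,6S,7R,8S)-1,5,7-trihydroxy-10-oxo-3-oxatricyclo[4.3.1.0(2,4)]decan-8-yl]-7-oxododec-2-enamide | CCCCCC(=O)CCC/C=C/C(=O)N[C@H]1C[C@@]2(O)C(=O)[C@H]([C@H](O)[C@@H]3O[C@@H]32)[C@H]1O | target

**Step count and risks**

Total step count: 18. Longest linear sequence: 15 steps (1, 2, 4–12, 15–18).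

Steps most likely to fail:

Step 11 (key step). The dienolate may be alkylated at oxygen (six-membered cyclic enol ether) or may attack sulfur or the Boc carbonyl of the hard sulfamidate instead of forming the C2–C3 bond, and any enolate formed at C5 may expel a β-silyloxy group and aromatise ring B. The fallback replaces the sulfamidate by a softer carbon electrophile and sets out from 15. Appel iodination (I2, PPh3, imidazole, CH2Cl2, 0 °C) should give the primary iodide F1. Boc2O with DMAP in MeCN then gives the N,N-di-Boc iodide F2, which has no acidic N–H and so cannot close to an aziridine. KN(SiMe3)2 in dilute THF at −78 °C should close ring A by the classical intramolecular enolate/alkyl iodide alkylation (here through the same linear dienolate) to the bicyclic N,N-di-Boc compound F3. Mg(ClO4)2 (cat.) in MeCN at 50 °C removes one Boc group, and the route is rejoined at 20.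

Step 7. Simple diastereoselection may be poor: if the titanium enolate reacts through a chair instead of a boat transition state, the 5,9-anti aldol or a mixture results. The fallback uses an open transition state and sets out from 9. LiN(i-Pr)2 then Me3SiCl (THF, −78 °C) gives the trimethylsilyl dienol ether F4. Fluoride-catalysed aldol addition of F4 to 10 with (Me2N)3S+ Me3SiF2− (10 mol%) in THF at −78 °C, a method that is syn-selective for cyclic enol silanes whatever their geometry, should give the O-trimethylsilyl aldol F5 with the same facial preferences on both partners. K2CO3 in MeOH at 0 °C removes the TMS group, and the route is rejoined at 13.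

Step 10. Over-oxidation may occur: the Ru oxidant may attack the enol-ether alkene of ring B or the anisyl ring while sulfur is being oxidised. The fallback installs the sulfamidate before the alkene-bearing fragment is attached; it sets out from 9 and commercial N-Boc-L-serine methyl ester. The ester is converted by the same two-stage protocol (SOCl2/pyridine, then RuCl3·xH2O/NaIO4), with no alkene or anisyl group present, into the sulfamidate ester F6. i-Bu2AlH in CH2Cl2 at −78 °C gives the sulfamidate aldehyde F7, which is used cold and at once. Titanium enolate 12, made from 9 as in step 7, is added to F7 to give the aldol F8. TBSOTf/2,6-lutidine then gives 17, so steps 8–10 are bypassed.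

**Further compounds**

F1 | step 11 | primary iodide from 15 (CH2OH replaced by CH2I; N-Boc, both TBS ethers and the enone unchanged) | CC(C)(C)OC(=O)N[C@@H](CI)[C@H](O[Si](C)(C)C(C)(C)C)[C@@H]1C(=O)C(OCc2ccc(OC)cc2)=CC[C@H]1O[Si](C)(C)C(C)(C)C
F2 | step 11 | N,N-di-Boc derivative of iodide F1 | CC(C)(C)OC(=O)N(C(=O)OC(C)(C)C)[C@@H](CI)[C@H](O[Si](C)(C)C(C)(C)C)[C@@H]1C(=O)C(OCc2ccc(OC)cc2)=CC[C@H]1O[Si](C)(C)C(C)(C)C
F3 | step 11 | N,N-di-Boc analogue of bicyclic carbamate 20 | CC(C)(C)OC(=O)N(C(=O)OC(C)(C)C)[C@H]1C[C@@]2(OCc3ccc(OC)cc3)C(=O)[C@H]([C@H](O[Si](C)(C)C(C)(C)C)C=C2)[C@H]1O[Si](C)(C)C(C)(C)C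
F4 | step 7 | {[(3R)-3-(TBS-oxy)-6-(4-methoxybenzyloxy)cyclohexa-1,5-dien-1-yl]oxy}trimethylsilane | C[Si](C)(C)OC1=C[C@H](O[Si](C)(C)C(C)(C)C)CC=C1OCc1ccc(OC)cc1
F5 | step 7 | O-trimethylsilyl ether of aldol 13 (TMS on the C9 oxygen) | CC(C)(C)OC(=O)N1[C@@H](COC1(C)C)[C@H](O[Si](C)(C)C)[C@@H]2C(=O)C(OCc3ccc(OC)cc3)=CC[C@H]2O[Si](C)(C)C(C)(C)C
F6 | step 10 | 3-tert-butyl 4-methyl (4S)-1,2,3-oxathiazolidine-3,4-dicarboxylate 2,2-dioxide | COC(=O)[C@@H]1COS(=O)(=O)N1C(=O)OC(C)(C)C
F7 | step 10 | tert-butyl (4S)-4-formyl-1,2,3-oxathiazolidine-3-carboxylate 2,2-dioxide | O=C[C@@H]1COS(=O)(=O)N1C(=O)OC(C)(C)C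
F8 | step 10 | C9-hydroxy analogue of sulfamidate 17 (free OH in place of the C9 TBS ether) | CC(C)(C)OC(=O)N1[C@@H](COS1(=O)=O)[C@H](O)[C@@H]2C(=O)C(OCc3ccc(OC)cc3)=CC[C@H]2O[Si](C)(C)C(C)(C)C
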